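**Retrosynthetic overview**
1. The last bond made is the O7–CH2 ether. It comes from a Mitsunobu union of isofraxidin with the (2R,3R)-epoxy diol, which touches no stereocentre.
2. Isofraxidin comes from 6,7,8-trimethoxycoumarin by chloride cleavage of the only para-conjugated methoxy group (O-7).
3. Key disconnection: the benzene and pyranone rings are taken apart together to 2,3,4-trimethoxy-4-vinylcyclobutenone and ethyl (Z)-3-iodoacrylate (Heck, 4π opening, 6π closure and lactonisation in one flask). The cyclobutenone comes from dimethyl squarate, which supplies all four contiguous ring oxygens.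
4. The side chain comes from geraniol. Sharpless epoxidation sets both stereocentres, and a Schenck ene transposition then gives the E-allylic tertiary alcohol.
5. Ring order: the epoxide forms on its own branch, and the benzene and pyranone rings form together on the other. The four-membered ring is sacrificial.

Assumption: tributyl(vinyl)stannane, ethyl (Z)-3-iodoacrylate and D-(−)-diethyl tartrate are taken as catalogue chemicals. The cyclobutenone stereocentre is left racemic because aromatisation erases it.

**Step 1**
Reactants: 1 dimethyl squarate; 2 tributyl(vinyl)stannane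
Product: 5 (±)-2,3,4-trimethoxy-4-vinylcyclobut-2-en-1-one, via vinyllithium 3 (not isolated), via lithium alkoxide adduct 4 (not isolated)
Conditions: 2, n-BuLi (0.95 equiv to 2), THF, −78 °C, 1 h; cannulate into 1, THF, −78 °C; MeOTf (1.5 equiv), −78 to 0 °C
Reagents that add atoms: methyl triflate (MeOTf), COS(=O)(=O)C(F)(F)F
Why: Tin–lithium exchange gives vinyllithium, which adds 1,2 to one of the two equivalent squarate carbonyls (organolithium 1,2-addition to a squarate ester), and MeOTf O-methylates the lithium alkoxide in the flask; the new stereocentre is racemic and is erased in step 2.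

**Step 2 (key step)**
Reactants: 5 (±)-2,3,4-trimethoxy-4-vinylcyclobut-2-en-1-one; 6 ethyl (Z)-3-iodoacrylate (1.3 equiv)
Product: 10 6,7,8-trimethoxycoumarin, via Heck dienoate 7 (not isolated), via dienylketene 8 (not isolated), via Z-hydroxycinnamate 9 (not isolated)
Conditions: Pd(OAc)2 (5 mol%), AgOAc (1.1 equiv), DMF, Ar, dark, 45 °C, 14 h; then same flask, 115 °C, 3 h
Reagents that add atoms: none
Why: Proposed new method: a vinyl group on a fully substituted, oxygen-bearing carbon is a proven terminal- and E-selective Heck acceptor (2-methylbut-3-en-2-ol behaves this way), and silver-assisted Jeffery-type vinylation runs below the ring-opening threshold of the cyclobutenone, avoids base-induced loss of HI from 6 and keeps its Z geometry, so 7 accumulates at 45 °C; on heating, conrotatory 4π opening with the C4 methoxy group turning outward places the dienoate arm next to the ketene in 8, and 6π closure and tautomerisation give phenol 9, whose Z-ester lies on the new OH and lactonises, so the benzene and pyranone rings both form in this one flask; the closest known reaction types are the Moore–Liebeskind benzannulation of 4-alkenylcyclobutenones to phenols and the spontaneous lactonisation of Z-2-hydroxycinnamates.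

**Step 3**
Reactants: 10 6,7,8-trimethoxycoumarin
Product: 11 isofraxidin (7-hydroxy-6,8-dimethoxycoumarin)
Conditions: LiCl (5 equiv), DMF, 150 °C, 16 h; 1 M HCl work-up
Reagents that add atoms: none
Why: This is an SN2 dealkylation of an activated aryl methyl ether by chloride, in which only the 7-methoxy group is para to the C4a–C4=C3–C2=O acceptor and so releases a conjugated umbelliferone-type phenoxide, and it is also twisted out of plane by two ortho methoxy groups, the same selectivity that turns 3,4,5-trimethoxybenzaldehyde into syringaldehyde.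

**Step 4**
Reactants: 12 geraniol
Product: 13 (2R,3R)-2,3-epoxygeraniol
Conditions: Ti(OiPr)4 (5 mol%), D-(−)-diethyl tartrate (7 mol%), t-BuOOH (1.5 equiv, decane), 4 Å MS, CH2Cl2, −20 °C
Reagents that add atoms: tert-butyl hydroperoxide, CC(C)(C)OO
Why: In this Katsuki–Sharpless asymmetric epoxidation the Ti(OiPr)4/tartrate catalyst binds the allylic alcohol and, with the D-(−)-tartrate, delivers oxygen to the alkene face that gives the (2R,3R)-epoxide (about 95% ee), so both stereocentres are set at once, the trans relation of CH2OH and chain comes from the E-alkene, and the isolated 6,7-alkene is untouched.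

**Step 5**
Reactants: 13 (2R,3R)-2,3-epoxygeraniol
Product: 15 (2R,3R,5E)-2,3-epoxy-3,7-dimethyloct-5-ene-1,7-diol, via allylic hydroperoxide 14 (not isolated)
Conditions: O2, tetraphenylporphyrin (0.5 mol%), white LED, CH2Cl2, 0 °C; then PPh3 (1.1 equiv), 0 °C to rt; chromatography
Reagents that add atoms: dioxygen, O=O
Why: In the Schenck ene reaction singlet oxygen attacks the only remaining alkene, abstraction of a C5 hydrogen puts OOH on the tertiary carbon and gives the E-5,6-alkene, and PPh3 reduces O–O without touching the epoxide, so the two stereocentres are carried through unchanged (the isopropenyl regioisomer forms in similar amount and is separated).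

**Step 6**
Reactants: 11 isofraxidin; 15 (2R,3R,5E)-2,3-epoxy-3,7-dimethyloct-5-ene-1,7-diol
Product: 16 7-{[(2R,3R)-3-[(2E)-4-hydroxy-4-methylpent-2-en-1-yl]-3-methyloxiran-2-yl]methoxy}-6,8-dimethoxy-2H-chromen-2-one (target)
Conditions: PPh3 (1.3 equiv), DIAD (1.3 equiv), THF, 0 °C to rt
Reagents that add atoms: none
Why: In this Mitsunobu etherification the acidic phenol (pKa about 8) displaces the oxyphosphonium of the primary alcohol by SN2 at the CH2 group, so the adjacent epoxide stereocentres keep their (2R,3R) configuration, and the tertiary allylic alcohol is too hindered to be activated.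

**Compound list**
1 | dimethyl squarate (3,4-dimethoxycyclobut-3-ene-1,2-dione) | COC1=C(OC)C(=O)C1=O | starting material
2 | tributyl(vinyl)stannane | C=C[Sn](CCCC)(CCCC)CCCC | starting material
3 | vinyllithium | [Li]C=C | intermediate
4 | lithium 2,3-dimethoxy-4-oxo-1-vinylcyclobut-2-en-1-olate (racemic) | [Li+].[O-]C1(C=C)C(OC)=C(OC)C1=O | intermediate
5 | (±)-2,3,4-trimethoxy-4-vinylcyclobut-2-en-1-one | COC1=C(OC)C(OC)(C=C)C1=O | intermediate
6 | ethyl (Z)-3-iodoacrylate | CCOC(=O)/C=C\I | starting material
7 | ethyl (2Z,4E)-5-(1,2,3-trimethoxy-4-oxocyclobut-2-en-1-yl)penta-2,4-dienoate (racemic) | CCOC(=O)/C=C\C=C\C1(OC)C(OC)=C(OC)C1=O | intermediate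
8 | ethyl (2Z,4E,6Z)-6,7,8-trimethoxy-9-oxonona-2,4,6,8-tetraenoate (dienylketene) | O=C=C(OC)/C(OC)=C(OC)\C=C\C=C/C(=O)OCC | intermediate
9 | ethyl (Z)-3-(2-hydroxy-3,4,5-trimethoxyphenyl)acrylate | CCOC(=O)/C=C\c1cc(OC)c(OC)c(OC)c1O | intermediate
10 | 6,7,8-trimethoxycoumarin | COc1cc2ccc(=O)oc2c(OC)c1OC | intermediate
11 | isofraxidin (7-hydroxy-6,8-dimethoxycoumarin) | COc1cc2ccc(=O)oc2c(OC)c1O | intermediate
12 | geraniol | CC(C)=CCC/C(C)=C/CO | starting material
13 | (2R,3R)-2,3-epoxygeraniol | OC[C@H]1O[C@]1(C)CCC=C(C)C | intermediate
14 | (2R,3R,5E)-2,3-epoxy-7-hydroperoxy-3,7-dimethyloct-5-en-1-ol | OC[C@H]1O[C@]1(C)C/C=C/C(C)(C)OO | intermediate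
15 | (2R,3R,5E)-2,3-epoxy-3,7-dimethyloct-5-ene-1,7-diol | OC[C@H]1O[C@]1(C)C/C=C/C(C)(C)O | intermediate
16 | 7-{[(2R,3R)-3-[(2E)-4-hydroxy-4-methylpent-2-en-1-yl]-3-methyloxiran-2-yl]methoxy}-6,8-dimethoxy-2H-chromen-2-one | COc1cc2ccc(=O)oc2c(OC)c1OC[C@H]1O[C@]1(C)C/C=C/C(C)(C)O | target

**Totals**
- Total step count: 6
- Longest linear sequence: 4 (steps 1, 2, 3, 6)

**Three steps most likely to fail**

(a) Step 2.
- Risk: the Heck stage may stall on the neopentyl-type vinyl group. The cyclobutylcarbinyl–palladium intermediate may open the strained ring by β-carbon elimination. The Z-ester may also leak to E, which blocks lactonisation.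
- Fallback: it sets out from 1 and comes back at 7. (E)-1,2-Bis(tributylstannyl)ethene and n-BuLi (THF, −78 °C) give (E)-2-(tributylstannyl)vinyllithium F1. This is added to 1 and quenched with MeOTf to give racemic 2,3,4-trimethoxy-4-[(E)-2-(tributylstannyl)vinyl]cyclobut-2-en-1-one F2. Stille coupling of F2 with 6 (Pd2(dba)3, AsPh3, CuI, DMF, rt) makes the C–C bond at a predefined carbon with retention of both alkene geometries and gives 7 as an isolated compound. Heating 7 alone in toluene at 110 °C takes it through 8 and 9 to 10.

(b) Step 3.
- Risk: at 150 °C chloride may also attack the 8- or 6-methoxy group, or amine from degrading DMF may open the lactone.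
- Fallback: it sets out from 5 and comes back at 11, and it marks O-7 before the arene exists instead of differentiating three methoxy groups afterwards. C3 of 5 is the β-carbon of a vinylogous ester and becomes C7 of the coumarin. 4-Methoxybenzyl alcohol (3 equiv) with NaH (10 mol%) and 4 Å sieves in THF at 0 °C therefore exchanges only that methoxy group by conjugate addition–elimination, giving racemic 2,4-dimethoxy-3-[(4-methoxybenzyl)oxy]-4-vinylcyclobut-2-en-1-one F3. F3 and 6 under the conditions of step 2 give 6,8-dimethoxy-7-[(4-methoxybenzyl)oxy]coumarin F4. TFA and anisole in CH2Cl2 at 0 °C then release 11.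

(c) Step 5.
- Risk: singlet oxygen abstracts from the C5 methylene and from the cis methyl group at similar rates. The yield of 15 is therefore capped near 45%, and the separation may be poor.
- Fallback: it sets out from 12 and comes back at 15, replacing the pericyclic oxygenation by an ionic, regiospecific transposition done before the epoxide is present. N-(Phenylseleno)phthalimide, water and catalytic camphorsulfonic acid in CH2Cl2 add PhSe/OH in the Markovnikov sense to the more electron-rich 6,7-alkene of 12. This gives (2E)-3,7-dimethyl-6-(phenylselanyl)oct-2-ene-1,7-diol F5. H2O2 in THF/pyridine forms the selenoxide, which can eliminate only towards C5 and gives (2E,5E)-3,7-dimethylocta-2,5-diene-1,7-diol F6. Sharpless epoxidation of F6 under the conditions of step 4 takes only the primary allylic alcohol, because the tertiary one is a very poor substrate, and gives 15.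

**Further compounds**
F1 | step 2 | (E)-2-(tributylstannyl)vinyllithium | [Li]/C=C/[Sn](CCCC)(CCCC)CCCC
F2 | step 2 | (±)-2,3,4-trimethoxy-4-[(E)-2-(tributylstannyl)vinyl]cyclobut-2-en-1-one | COC1=C(OC)C(OC)(/C=C/[Sn](CCCC)(CCCC)CCCC)C1=O
F3 | step 3 | (±)-2,4-dimethoxy-3-[(4-methoxybenzyl)oxy]-4-vinylcyclobut-2-en-1-one | COC1=C(OCc2ccc(OC)cc2)C(OC)(C=C)C1=O
F4 | step 3 | 6,8-dimethoxy-7-[(4-methoxybenzyl)oxy]coumarin | COc1cc2ccc(=O)oc2c(OC)c1OCc1ccc(OC)cc1
F5 | step 5 | (2E)-3,7-dimethyl-6-(phenylselanyl)oct-2-ene-1,7-diol (racemic at C6) | CC(C)(O)C([Se]c1ccccc1)CC/C(C)=C/CO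
F6 | step 5 | (2E,5E)-3,7-dimethylocta-2,5-diene-1,7-diol | CC(C)(O)/C=C/C/C(C)=C/CO
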